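Numbering the target as a decalin (C1 bearing the pentyl chain, C2 the ketone, C4a and C8a the ring-fusion carbons), everything rests on cutting the C5–C6 bond of ring B (C4a, C5, C6, C7, C8, C8a). The feature exploited is the secondary carbinol on quaternary C6: an oxygen beside a fully substituted carbon is the imprint of a trisubstituted epoxide opened reductively. A monocyclic ring A precursor with an exocyclic methylene at C4a and a Sharpless epoxy alcohol tethered to C8a is treated with Cp2TiCl; the tertiary radical closes ring B 6-endo, sets C6 and, after hydrogen-atom transfer, the trans ring fusion, delivering the side-chain diol directly.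

Key step: step 10

Remark: (S)-(+)-linalool is taken as purchased in high enantiomeric purity; the stereocentre it supplies is not touched afterwards. Monocyclic intermediates are named as 1,4-dioxaspiro[4.5]decanes (C5 spiro carbon, C8 carbonyl or methylidene carbon).

Step 1
Reactants: 1 (S)-(+)-linalool
Product: 3 (2S)-2-methylpentane-1,2,5-triol, via hydroxy dialdehyde 2 (not isolated)
Conditions: O3, CH2Cl2/MeOH, −78 °C; then NaBH4 (excess), −78 °C to rt
Reagents that add atoms: ozone, [O-][O+]=O
Why: Ozonolysis cleaves both alkenes and borohydride reduces the hydroxy dialdehyde (and the acetone and formaldehyde set free) in the same flask, the tertiary carbinol stereocentre being untouched (ozonolysis with reductive work-up).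

Step 2
Reactants: 3 (2S)-2-methylpentane-1,2,5-triol
Product: 4 3-[(4S)-2,2,4-trimethyl-1,3-dioxolan-4-yl]propan-1-ol
Conditions: Me2C(OMe)2, TsOH·H2O (cat.), acetone, rt
Reagents that add atoms: 2,2-dimethoxypropane, COC(C)(C)OC
Why: Acid-catalysed transketalisation should close the five-membered dioxolane across the 1,2-diol and leave the remote primary hydroxyl free.

Step 3
Reactants: 4 3-[(4S)-2,2,4-trimethyl-1,3-dioxolan-4-yl]propan-1-ol
Product: 5 (4S)-4-(3-bromopropyl)-2,2,4-trimethyl-1,3-dioxolane
Conditions: CBr4, PPh3, imidazole, CH2Cl2, 0 °C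
Reagents that add atoms: carbon tetrabromide, BrC(Br)(Br)Br
Why: Appel bromination of the primary alcohol, buffered so that the acetonide survives.

Step 4
Reactants: 5 (4S)-4-(3-bromopropyl)-2,2,4-trimethyl-1,3-dioxolane; 6 1,4-dioxaspiro[4.5]dec-6-en-8-one
Product: 9 (6R,7R)-7-methyl-6-{3-[(4S)-2,2,4-trimethyl-1,3-dioxolan-4-yl]propyl}-1,4-dioxaspiro[4.5]decan-8-one, via Grignard reagent 7 (not isolated), via magnesium enolate 8 (not isolated)
Conditions: 5, Mg, Et2O, rt; then 6, CuBr·SMe2 (5 mol %), Josiphos-type ferrocenyl diphosphine (6 mol %, enantiomer chosen for 6R), t-BuOMe, −78 °C; then MeI, DMPU, −78 to 0 °C; aq NH4Cl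
Reagents that add atoms: iodomethane, CI
Why: Copper-catalysed asymmetric conjugate addition of a Grignard reagent to a cyclohexenone should set C6 (6R) by ligand control, and the regiodefined magnesium enolate is C-methylated in the same flask anti to the new chain (the C7 configuration is erased again in step 5), any 6S material being a diastereomer because of the enantiopure dioxolane.

Step 5
Reactants: 9 (6R,7R)-7-methyl-6-{3-[(4S)-2,2,4-trimethyl-1,3-dioxolan-4-yl]propyl}-1,4-dioxaspiro[4.5]decan-8-one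
Product: 11 (6R,7R)-7-methyl-7-(3-oxobutyl)-6-{3-[(4S)-2,2,4-trimethyl-1,3-dioxolan-4-yl]propyl}-1,4-dioxaspiro[4.5]decan-8-one, via chiral imine 10 (not isolated)
Conditions: (R)-1-phenylethylamine, toluene, 4 Å MS, reflux; then methyl vinyl ketone, THF, 40 °C; then 10% aq AcOH, rt
Reagents that add atoms: methyl vinyl ketone, C=CC(C)=O
Why: In this d'Angelo deracemising Michael addition the secondary enamine tautomer of the imine should add to the enone at the more substituted α-carbon through an aza-ene-like transition state, on the face anti to the neighbouring C6 chain, which is also the face favoured by the (R)-amine in the parent 2-methylcyclohexanone series, so the quaternary carbon forms with methyl cis to the C6 chain and the neutral medium stops before any aldol closure.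

Step 6
Reactants: 11 (6R,7R)-7-methyl-7-(3-oxobutyl)-6-{3-[(4S)-2,2,4-trimethyl-1,3-dioxolan-4-yl]propyl}-1,4-dioxaspiro[4.5]decan-8-one
Product: 12 ethyl (2E)-3-methyl-5-[(6R,7R)-7-methyl-8-oxo-6-{3-[(4S)-2,2,4-trimethyl-1,3-dioxolan-4-yl]propyl}-1,4-dioxaspiro[4.5]decan-7-yl]pent-2-enoate
Conditions: (EtO)2P(O)CH2CO2Et, NaH, THF, 0 °C to reflux; minor Z isomer removed by chromatography
Reagents that add atoms: triethyl phosphonoacetate, CCOC(=O)CP(=O)(OCC)OCC
Why: Horner–Wadsworth–Emmons olefination should take only the unhindered methyl ketone, the ring ketone beside the quaternary carbon being too shielded, and should favour the E enoate.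

Step 7
Reactants: 12 ethyl (2E)-3-methyl-5-[(6R,7R)-7-methyl-8-oxo-6-{3-[(4S)-2,2,4-trimethyl-1,3-dioxolan-4-yl]propyl}-1,4-dioxaspiro[4.5]decan-7-yl]pent-2-enoate
Product: 13 ethyl (2E)-3-methyl-5-[(6R,7R)-7-methyl-8-methylidene-6-{3-[(4S)-2,2,4-trimethyl-1,3-dioxolan-4-yl]propyl}-1,4-dioxaspiro[4.5]decan-7-yl]pent-2-enoate
Conditions: Ph3PCH3Br, KN(SiMe3)2, THF, 0 to 50 °C
Reagents that add atoms: methyltriphenylphosphonium bromide, [Br-].C[P+](c1ccccc1)(c1ccccc1)c1ccccc1
Why: Wittig methylenation of the remaining α-quaternary ketone with the salt-free ylide, to which the β,β-disubstituted enoate should be inert.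

Step 8
Reactants: 13 ethyl (2E)-3-methyl-5-[(6R,7R)-7-methyl-8-methylidene-6-{3-[(4S)-2,2,4-trimethyl-1,3-dioxolan-4-yl]propyl}-1,4-dioxaspiro[4.5]decan-7-yl]pent-2-enoate
Product: 14 (2E)-3-methyl-5-[(6R,7R)-7-methyl-8-methylidene-6-{3-[(4S)-2,2,4-trimethyl-1,3-dioxolan-4-yl]propyl}-1,4-dioxaspiro[4.5]decan-7-yl]pent-2-en-1-ol
Conditions: i-Bu2AlH (2.5 equiv), CH2Cl2, −78 °C; aq potassium sodium tartrate
Reagents that add atoms: none
Why: 1,2-Reduction of the enoate by the aluminium hydride gives the allylic alcohol without touching the alkenes or the two ketals.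

Step 9
Reactants: 14 (2E)-3-methyl-5-[(6R,7R)-7-methyl-8-methylidene-6-{3-[(4S)-2,2,4-trimethyl-1,3-dioxolan-4-yl]propyl}-1,4-dioxaspiro[4.5]decan-7-yl]pent-2-en-1-ol
Product: 15 [(2R,3R)-3-methyl-3-{2-[(6R,7R)-7-methyl-8-methylidene-6-{3-[(4S)-2,2,4-trimethyl-1,3-dioxolan-4-yl]propyl}-1,4-dioxaspiro[4.5]decan-7-yl]ethyl}oxiran-2-yl]methanol
Conditions: Ti(Oi-Pr)4 (10 mol %), D-(−)-diethyl tartrate (12 mol %), t-BuOOH, 4 Å MS, CH2Cl2, −20 °C
Reagents that add atoms: tert-butyl hydroperoxide, CC(C)(C)OO
Why: Sharpless asymmetric epoxidation touches only the allylic alcohol (not the exocyclic methylene) and, with the D-tartrate on an E geraniol-type alkene, should give the (2R,3R) epoxide by reagent control, which fixes the future carbinol carbon.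

Step 10
Reactants: 15 [(2R,3R)-3-methyl-3-{2-[(6R,7R)-7-methyl-8-methylidene-6-{3-[(4S)-2,2,4-trimethyl-1,3-dioxolan-4-yl]propyl}-1,4-dioxaspiro[4.5]decan-7-yl]ethyl}oxiran-2-yl]methanol
Product: 16 (1S)-1-[(1'R,4a'S,6'S,8a'S)-6',8a'-dimethyl-1'-{3-[(4S)-2,2,4-trimethyl-1,3-dioxolan-4-yl]propyl}octahydro-1'H-spiro[1,3-dioxolane-2,2'-naphthalen]-6'-yl]ethane-1,2-diol
Conditions: Cp2TiCl2 (2.5 equiv), Mn dust, THF, rt (gives green Cp2TiCl); added slowly to 15 and H2O (10 equiv) in THF (0.01 M), rt; aq NaH2PO4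
Reagents that add atoms: none
Why: Cp2TiCl (trivalent titanium, made in the flask) transfers one electron to the epoxide and cleaves its more substituted C–O bond, giving the tertiary β-titanoxy radical at C6 while the carbinol carbon keeps the configuration set in step 9; this radical attacks the CH2 terminus of the exocyclic alkene, the new tertiary C4a radical is reduced by hydrogen-atom transfer from the aqua complex of Cp2TiCl, and work-up frees the diol from its titanium alkoxide. The closest known reaction type is the Nugent–RajanBabu epoxide–olefin radical cyclisation in its titanocene-mediated 6-endo epoxypolyene form with water as the hydrogen source. Ring B closes by 6-endo-trig attack through a chair transition state fused like a trans-decalin to ring A, whose conformation is fixed by the trans-diequatorial chains at C1 and C8a. C6 is controlled by that chair: the bulky CH(OTi)CH2OH group lies equatorial, so the C6 methyl ends up axial and anti to the angular methyl; C4a is controlled by axial hydrogen delivery anti to the adjacent axial angular methyl, which gives the trans fusion. The step needs 6-endo over 5-exo closure, secured by the fully substituted internal alkene carbon and the tertiary radical formed; ring closure before reduction of the first radical, secured by high dilution, slow addition and only a small excess of water; and no radical attack on a carbonyl, secured by the ketal at C2.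

Step 11
Reactants: 16 (1S)-1-[(1'R,4a'S,6'S,8a'S)-6',8a'-dimethyl-1'-{3-[(4S)-2,2,4-trimethyl-1,3-dioxolan-4-yl]propyl}octahydro-1'H-spiro[1,3-dioxolane-2,2'-naphthalen]-6'-yl]ethane-1,2-diol
Product: 17 (1R,4aS,6S,8aS)-6-[(1S)-1,2-dihydroxyethyl]-1-[(4S)-4,5-dihydroxy-4-methylpentyl]-6,8a-dimethyloctahydronaphthalen-2(1H)-one
Conditions: 1 M aq HCl, THF, rt
Reagents that add atoms: water, O
Why: Aqueous acid hydrolyses the dioxolane ketal and the acetonide together, and C1, now α to the ketone, already carries its chain in the thermodynamically preferred equatorial position, so no epimerisation is expected.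

Compound list
1 | (S)-(+)-linalool, (3S)-3,7-dimethylocta-1,6-dien-3-ol | C[C@@](O)(C=C)CCC=C(C)C | starting material
2 | (2S)-2-hydroxy-2-methylpentanedial (largely as its lactol) | C[C@@](O)(C=O)CCC=O | intermediate (not isolated)
3 | (2S)-2-methylpentane-1,2,5-triol | C[C@@](O)(CO)CCCO | intermediate
4 | 3-[(4S)-2,2,4-trimethyl-1,3-dioxolan-4-yl]propan-1-ol | C[C@@]1(COC(C)(C)O1)CCCO | intermediate
5 | (4S)-4-(3-bromopropyl)-2,2,4-trimethyl-1,3-dioxolane | C[C@@]1(COC(C)(C)O1)CCCBr | intermediate
6 | 1,4-dioxaspiro[4.5]dec-6-en-8-one | O=C1C=CC2(OCCO2)CC1 | starting material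
7 | {3-[(4S)-2,2,4-trimethyl-1,3-dioxolan-4-yl]propyl}magnesium bromide | C[C@@]1(COC(C)(C)O1)CCC[Mg]Br | intermediate (not isolated)
8 | bromomagnesium (6R)-6-{3-[(4S)-2,2,4-trimethyl-1,3-dioxolan-4-yl]propyl}-1,4-dioxaspiro[4.5]dec-7-en-8-olate | C[C@@]1(COC(C)(C)O1)CCC[C@H]2C3(OCCO3)CCC(O[Mg]Br)=C2 | intermediate (not isolated)
9 | (6R,7R)-7-methyl-6-{3-[(4S)-2,2,4-trimethyl-1,3-dioxolan-4-yl]propyl}-1,4-dioxaspiro[4.5]decan-8-one (6,7-trans) | C[C@@]1(COC(C)(C)O1)CCC[C@H]2C3(OCCO3)CCC(=O)[C@@H]2C | intermediate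
10 | N-[(1R)-1-phenylethyl] imine of 9 (C7 epimers, in equilibrium with the secondary enamine) | C[C@@]1(COC(C)(C)O1)CCC[C@H]2C3(OCCO3)CCC(=N[C@H](C)c4ccccc4)C2C | intermediate (not isolated)
11 | (6R,7R)-7-methyl-7-(3-oxobutyl)-6-{3-[(4S)-2,2,4-trimethyl-1,3-dioxolan-4-yl]propyl}-1,4-dioxaspiro[4.5]decan-8-one | C[C@@]1(COC(C)(C)O1)CCC[C@H]2C3(OCCO3)CCC(=O)[C@]2(C)CCC(C)=O | intermediate
12 | ethyl (2E)-3-methyl-5-[(6R,7R)-7-methyl-8-oxo-6-{3-[(4S)-2,2,4-trimethyl-1,3-dioxolan-4-yl]propyl}-1,4-dioxaspiro[4.5]decan-7-yl]pent-2-enoate | C[C@@]1(COC(C)(C)O1)CCC[C@H]2C3(OCCO3)CCC(=O)[C@]2(C)CC/C(C)=C/C(=O)OCC | intermediate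
13 | ethyl (2E)-3-methyl-5-[(6R,7R)-7-methyl-8-methylidene-6-{3-[(4S)-2,2,4-trimethyl-1,3-dioxolan-4-yl]propyl}-1,4-dioxaspiro[4.5]decan-7-yl]pent-2-enoate | C[C@@]1(COC(C)(C)O1)CCC[C@H]2C3(OCCO3)CCC(=C)[C@]2(C)CC/C(C)=C/C(=O)OCC | intermediate
14 | (2E)-3-methyl-5-[(6R,7R)-7-methyl-8-methylidene-6-{3-[(4S)-2,2,4-trimethyl-1,3-dioxolan-4-yl]propyl}-1,4-dioxaspiro[4.5]decan-7-yl]pent-2-en-1-ol | C[C@@]1(COC(C)(C)O1)CCC[C@H]2C3(OCCO3)CCC(=C)[C@]2(C)CC/C(C)=C/CO | intermediate
15 | [(2R,3R)-3-methyl-3-{2-[(6R,7R)-7-methyl-8-methylidene-6-{3-[(4S)-2,2,4-trimethyl-1,3-dioxolan-4-yl]propyl}-1,4-dioxaspiro[4.5]decan-7-yl]ethyl}oxiran-2-yl]methanol | C[C@@]1(COC(C)(C)O1)CCC[C@H]2C3(OCCO3)CCC(=C)[C@]2(C)CC[C@@]4(C)O[C@@H]4CO | intermediate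
16 | (1S)-1-[(1'R,4a'S,6'S,8a'S)-6',8a'-dimethyl-1'-{3-[(4S)-2,2,4-trimethyl-1,3-dioxolan-4-yl]propyl}octahydro-1'H-spiro[1,3-dioxolane-2,2'-naphthalen]-6'-yl]ethane-1,2-diol (trans-fused; C2 ketal and side-chain acetonide of the target) | C[C@@]1(COC(C)(C)O1)CCC[C@H]2C3(OCCO3)CC[C@H]4C[C@@](C)([C@H](O)CO)CC[C@@]42C | intermediate
17 | (1R,4aS,6S,8aS)-6-[(1S)-1,2-dihydroxyethyl]-1-[(4S)-4,5-dihydroxy-4-methylpentyl]-6,8a-dimethyloctahydronaphthalen-2(1H)-one | C[C@@](O)(CO)CCC[C@H]1C(=O)CC[C@H]2C[C@@](C)([C@H](O)CO)CC[C@@]21C | target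

Total step count: 11. Longest linear sequence: 11 steps (1 to 17 through steps 1–11; enone 6 enters in step 4).

Steps most likely to fail

Step 10. Three things may go wrong:
- The first tertiary radical may be reduced, or lose a β-hydrogen, before it cyclises.
- Hydrogen may be delivered to C4a from the β face, because the axial C6 methyl shields the α face, which would give the cis fusion.
- The C4a radical may take a hydrogen intramolecularly from the CH2OH carbon.

The fallback separates ring closure from hydrogen delivery. It sets out from 15. Under anhydrous, titanium-catalytic conditions (Cp2TiCl2 10 mol %, Mn, 2,4,6-collidine hydrochloride, THF) the cyclised radical should end by β-hydride loss as the 4,4a-didehydro derivative of 16 F1, together with the 4a,5-didehydro derivative of 16 F2. Hydrogen-atom-transfer hydrogenation of this mixture (Mn(dpm)3, PhSiH3, t-BuOOH, i-PrOH), whose small donor is known to favour the more stable trans ring fusion, comes back to the route at 16.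

Step 4. Face discrimination at the β-carbon beside the spiro ketal may be insufficient, and proton exchange may cause over-methylation during enolate trapping. The fallback changes the substrate and the organometallic and sets out from Grignard reagent 7:
- Transmetalation with ZnCl2 (0.5 equiv, magnesium salts precipitated with dioxane) gives bis{3-[(4S)-2,2,4-trimethyl-1,3-dioxolan-4-yl]propyl}zinc F3.
- F3 is added under Cu(OTf)2/phosphoramidite catalysis to the symmetrical quinone monoketal 1,4-dioxaspiro[4.5]deca-6,9-dien-8-one F4, a desymmetrising conjugate addition of an established type.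
- The zinc enolate is methylated (MeI, DMPU) to (6R,7R)-7-methyl-6-{3-[(4S)-2,2,4-trimethyl-1,3-dioxolan-4-yl]propyl}-1,4-dioxaspiro[4.5]dec-9-en-8-one F5.
- Hydrogenation of the remaining enone double bond (H2, Pd/C, EtOAc) comes back to the route at 9.

Step 5. The aza-ene Michael addition may be slow at the congested tetrasubstituted enamine carbon, with competing reaction at the less substituted α-carbon or polymerisation of the enone. The fallback replaces the enamine by a regiodefined silyl enol ether and sets out from 9. TMSCl, NaI and Et3N in MeCN should give the thermodynamic enol ether (6R)-7-methyl-6-{3-[(4S)-2,2,4-trimethyl-1,3-dioxolan-4-yl]propyl}-8-(trimethylsilyloxy)-1,4-dioxaspiro[4.5]dec-7-ene F6. A Mukaiyama–Michael addition to methyl vinyl ketone (Sc(OTf)3 cat., CH2Cl2, −78 °C; aqueous work-up), with the C6 chain alone directing the anti approach, comes back to the route at 11.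

Further compounds
F1 | step 10 | 4,4a-didehydro derivative of 16 (ring A olefin) | C[C@@]1(COC(C)(C)O1)CCC[C@H]2C3(OCCO3)CC=C4C[C@@](C)([C@H](O)CO)CC[C@@]42C
F2 | step 10 | 4a,5-didehydro derivative of 16 (ring B olefin) | C[C@@]1(COC(C)(C)O1)CCC[C@H]2C3(OCCO3)CCC4=C[C@@](C)([C@H](O)CO)CC[C@@]42C
F3 | step 4 | bis{3-[(4S)-2,2,4-trimethyl-1,3-dioxolan-4-yl]propyl}zinc | C[C@@]1(COC(C)(C)O1)CCC[Zn]CCC[C@@]2(C)COC(C)(C)O2
F4 | step 4 | 1,4-dioxaspiro[4.5]deca-6,9-dien-8-one | O=C1C=CC2(OCCO2)C=C1
F5 | step 4 | (6R,7R)-7-methyl-6-{3-[(4S)-2,2,4-trimethyl-1,3-dioxolan-4-yl]propyl}-1,4-dioxaspiro[4.5]dec-9-en-8-one | C[C@@]1(COC(C)(C)O1)CCC[C@H]2C3(OCCO3)C=CC(=O)[C@@H]2C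
F6 | step 5 | (6R)-7-methyl-6-{3-[(4S)-2,2,4-trimethyl-1,3-dioxolan-4-yl]propyl}-8-(trimethylsilyloxy)-1,4-dioxaspiro[4.5]dec-7-ene | C[C@@]1(COC(C)(C)O1)CCC[C@H]2C3(OCCO3)CCC(O[Si](C)(C)C)=C2C
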